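The flavanone C ring (O1, C2, C3, C4, C4a, C8a) is reached by contraction of a seven-membered ring. O7'' of the flavone A ring, the later sulfate site, is ortho to C8'', and C8a of the flavanone A ring is ortho to the C4 carbonyl, so a C8a–O7'' diaryl ether ties C3, C4, C4a and C8a into a dibenzoxepinone. In one operation its C3 enolate adds to 4-benzyloxybenzaldehyde and the aldolate oxygen displaces O7'' at C8a (Smiles rearrangement): 7 becomes 6, C2–C3 and O1–C8a form, and only the 7''-OH is set free. Transfer hydrogenation with dynamic kinetic resolution then fixes (2R,3S).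

Key step: step 7

Remark: in compounds 1–11 the flavone carries its own apigenin locants (5, 7, 8, 4'); from 12 on these become 5'', 7'', 8'' and 4''', and unprimed locants belong to the flavanone unit. The target SMILES fixes no axial chirality about C3–C8'', so rotamers about that bond are taken to interconvert.

**Step 1**
Reactants: 1 apigenin; 2 allyl bromide
Product: 3 7-O-allylapigenin
Conditions: K2CO3 (1.1 equiv), DMF, rt
Reagents that add atoms: allyl bromide (2), C=CCBr
Why: Williamson etherification; the 7-OH, para to the pyrone carbonyl, is the most acidic phenol of apigenin and is alkylated first with one equivalent of base, while the chelated 5-OH stays untouched.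

**Step 2**
Reactants: 3 7-O-allylapigenin; 4 benzyl bromide
Product: 5 7-O-allyl-5,4'-di-O-benzylapigenin
Conditions: BnBr (2.5 equiv), K2CO3, Bu4NI (cat.), DMF, 80 °C
Reagents that add atoms: benzyl bromide (4), BrCc1ccccc1
Why: Williamson benzylation; excess reagent and heat also alkylate the hydrogen-bonded 5-OH, and both benzyl ethers later fall in the final hydrogenolysis.

**Step 3**
Reactants: 5 7-O-allyl-5,4'-di-O-benzylapigenin
Product: 6 8-allyl-5,4'-di-O-benzylapigenin (free 7-OH)
Conditions: PhNEt2, 200 °C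
Reagents that add atoms: none
Why: Aromatic Claisen rearrangement ([3,3] shift, then tautomerisation) delivers the allyl group to C8, the ortho position favoured by the higher C7–C8 bond order of the benzopyrone, and frees the 7-OH for the ether bridge.

**Step 4**
Reactants: 6 8-allyl-5,4'-di-O-benzylapigenin; 7 [3,5-bis(benzyloxy)phenyl]boronic acid
Product: 8 8-allyl-7-O-[3,5-bis(benzyloxy)phenyl]-5,4'-di-O-benzylapigenin
Conditions: Cu(OAc)2 (20 mol%), pyridine, 4 Å MS, O2 (1 atm), CH2Cl2, rt
Reagents that add atoms: [3,5-bis(benzyloxy)phenyl]boronic acid (7), OB(O)c1cc(OCc2ccccc2)cc(OCc2ccccc2)c1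
Why: Chan–Lam oxidative O-arylation joins the hindered, acidic 7-OH to the arylboronic acid at room temperature and leaves the allyl group untouched.

**Step 5**
Reactants: 8 8-allyl-7-O-[3,5-bis(benzyloxy)phenyl]-5,4'-di-O-benzylapigenin
Product: 10 flavon-8-ylacetic acid with the 7-aryloxy group, via arylacetaldehyde 9 (not isolated)
Conditions: OsO4 (2 mol%), NaIO4, 2,6-lutidine, dioxane/H2O, rt; then NaClO2, NaH2PO4, 2-methyl-2-butene, t-BuOH/H2O, 0 °C
Reagents that add atoms: osmium tetroxide, O=[Os](=O)(=O)=O; sodium periodate, [Na+].[O-]I(=O)(=O)=O; sodium chlorite, [Na+].[O-]Cl=O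
Why: Lemieux–Johnson cleavage of the terminal alkene (the electron-poor C2=C3 bond of the flavone is not dihydroxylated) and Pinnick oxidation of the crude aldehyde, with 2-methyl-2-butene to trap HOCl before it chlorinates the electron-rich rings.

**Step 6**
Reactants: 10 flavon-8-ylacetic acid with the 7-aryloxy group
Product: 12 dibenzoxepinone (flavone-fused 1,3-bis(benzyloxy)dibenzo[b,f]oxepin-10(11H)-one), via mixed trifluoroacetic anhydride 11 (not isolated)
Conditions: (CF3CO)2O, CH2Cl2, 0 °C to rt, high dilution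
Reagents that add atoms: none
Why: Intramolecular Friedel–Crafts acylation through the acyl trifluoroacetate; the tether reaches only the two equivalent positions ortho to the aryloxy group of the phloroglucinol-type ring, so the seven-membered ring closes (7-exo-trig) under conditions mild enough for the benzyl ethers.

**Step 7**
Reactants: 12 dibenzoxepinone; 13 4-(benzyloxy)benzaldehyde
Product: 15 racemic trans-5,7,4'-tri-O-benzyl-3-(5'',4'''-di-O-benzylapigenin-8''-yl)naringenin (free 7''-OH), via potassium aldolate 14 (not isolated)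
Conditions: t-BuOK (1.1 equiv), 13 (1.5 equiv), THF/DMF, −20 °C to rt; AcOH
Reagents that add atoms: 4-(benzyloxy)benzaldehyde (13), O=Cc1ccc(OCc2ccccc2)cc1
Why: tert-Butoxide forms the C3 enolate of 12 (activated by C4=O and the flavone ring), which adds to aldehyde 13; the aldolate oxygen of 14 then attacks C8a ipso through a spiro-Meisenheimer adduct and the flavone 7''-oxide leaves, an O-to-O Smiles rearrangement. The closest known reactions are the Smiles rearrangement of 2-hydroxyalkyl aryl ethers and the base-induced xanthone closure of 2-hydroxy-2'-alkoxybenzophenones, both intramolecular SNAr reactions at a carbon ortho to a carbonyl group. The six-membered ring closes by 6-exo-trig addition of the alkoxide to C8a followed by loss of the aryloxide, which opens the seven-membered ring, so the oxepinone loses one ring atom. C2 and C3 are under thermodynamic control here: aldol addition, enolisation at C3 and ring opening of the product to the chalcone are all reversible in base, so the racemic 2,3-trans isomer with both aryl groups equatorial results, and the absolute configuration is set in step 8. The step needs attack at C8a and not at C7''; C8a is activated by the directly conjugated ortho ketone, and an adduct formed at C7'' (a dihydrobenzofuran with a free ring-A phenoxide) would return through the same chalcone to 15, whose 7''-phenoxide, the conjugate base of a vinylogous acid, is the thermodynamic sink.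

**Step 8**
Reactants: 15 racemic trans-flavanone phenol
Product: 16 (2R,3R,4S)-flavan-4-ol (2,3-trans-3,4-cis; free 7''-OH)
Conditions: RuCl[(S,S)-TsDPEN](p-cymene) (3 mol%), HCO2H/Et3N, DBU, THF, 40 °C
Reagents that add atoms: none
Why: Noyori-type asymmetric transfer hydrogenation under dynamic kinetic resolution, the known behaviour of 2- and 3-substituted chroman-4-ones in base: C2 racemises by retro-oxa-Michael ring opening and re-closure and C3 by enolisation, while the (S,S) catalyst reduces fastest the stereoisomer that gives the (4S) alcohol with the 3-aryl group cis to the new OH and trans to the 2-aryl group, which fixes C2 as R and C3 in the target sense.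

**Step 9**
Reactants: 16 (2R,3R,4S)-flavan-4-ol
Product: 17 (2R,3S)-5,7,4'-tri-O-benzyl-3-(5'',4'''-di-O-benzylapigenin-8''-yl)naringenin (free 7''-OH)
Conditions: Dess–Martin periodinane, CH2Cl2, 0 °C
Reagents that add atoms: none
Why: Dess–Martin oxidation returns the C4 ketone under neutral conditions that neither open the ring nor enolise C3, so the (2R) centre from step 8 and the already trans, thermodynamically preferred C3 centre are kept.

**Step 10**
Reactants: 17 (2R,3S)-flavanone phenol
Product: 18 sodium 7''-O-sulfate of 17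
Conditions: SO3·pyridine (5 equiv), DMF/pyridine, 40 °C; then aq. NaHCO3
Reagents that add atoms: sulfur trioxide–pyridine complex, [O-]S(=O)(=O)[n+]1ccccc1; sodium hydrogencarbonate, [Na+].OC([O-])=O
Why: Sulfation of a phenol with the SO3–pyridine complex; the 7''-OH freed in step 7 is the only hydroxyl group in 17, so no site selectivity is needed, and the weakly basic medium does not open the flavanone.

**Step 11**
Reactants: 18 sodium 7''-O-sulfate
Product: 19 CNP0271389.1 (target)
Conditions: H2 (1 atm), 10% Pd/C, THF/MeOH, rt; then 1 M HCl (1.0 equiv), 0 °C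
Reagents that add atoms: none
Why: Hydrogenolysis of the five benzyl ethers over Pd/C under neutral conditions spares the aryl sulfate, the flavone C2''=C3'' bond, the C4 ketone and both stereocentres; brief cold acidification converts the sodium salt into the hydrogen sulfate.

**Compound list**

1 | apigenin, 5,7-dihydroxy-2-(4-hydroxyphenyl)-4H-chromen-4-one | O=c1cc(-c2ccc(O)cc2)oc2cc(O)cc(O)c12 | starting material
2 | allyl bromide | C=CCBr | starting material
3 | 7-O-allylapigenin, 5-hydroxy-2-(4-hydroxyphenyl)-7-(prop-2-en-1-yloxy)-4H-chromen-4-one | O=c1cc(-c2ccc(O)cc2)oc2cc(OCC=C)cc(O)c12 | intermediate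
4 | benzyl bromide | BrCc1ccccc1 | starting material
5 | 7-(allyloxy)-5-(benzyloxy)-2-[4-(benzyloxy)phenyl]-4H-chromen-4-one | O=c1cc(-c2ccc(OCc3ccccc3)cc2)oc2cc(OCC=C)cc(OCc3ccccc3)c12 | intermediate
6 | 8-allyl-5-(benzyloxy)-2-[4-(benzyloxy)phenyl]-7-hydroxy-4H-chromen-4-one | O=c1cc(-c2ccc(OCc3ccccc3)cc2)oc2c(CC=C)c(O)cc(OCc3ccccc3)c12 | intermediate
7 | [3,5-bis(benzyloxy)phenyl]boronic acid | OB(O)c1cc(OCc2ccccc2)cc(OCc2ccccc2)c1 | starting material
8 | 8-allyl-5-(benzyloxy)-2-[4-(benzyloxy)phenyl]-7-[3,5-bis(benzyloxy)phenoxy]-4H-chromen-4-one | O=c1cc(-c2ccc(OCc3ccccc3)cc2)oc2c(CC=C)c(Oc3cc(OCc4ccccc4)cc(OCc4ccccc4)c3)cc(OCc3ccccc3)c12 | intermediate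
9 | 2-{5-(benzyloxy)-2-[4-(benzyloxy)phenyl]-7-[3,5-bis(benzyloxy)phenoxy]-4-oxo-4H-chromen-8-yl}acetaldehyde | O=CCc1c(Oc2cc(OCc3ccccc3)cc(OCc3ccccc3)c2)cc(OCc2ccccc2)c2c(=O)cc(-c3ccc(OCc4ccccc4)cc3)oc12 | intermediate
10 | 2-{5-(benzyloxy)-2-[4-(benzyloxy)phenyl]-7-[3,5-bis(benzyloxy)phenoxy]-4-oxo-4H-chromen-8-yl}acetic acid | OC(=O)Cc1c(Oc2cc(OCc3ccccc3)cc(OCc3ccccc3)c2)cc(OCc2ccccc2)c2c(=O)cc(-c3ccc(OCc4ccccc4)cc3)oc12 | intermediate
11 | mixed anhydride of acid 10 with trifluoroacetic acid | O=C(Cc1c(Oc2cc(OCc3ccccc3)cc(OCc3ccccc3)c2)cc(OCc2ccccc2)c2c(=O)cc(-c3ccc(OCc4ccccc4)cc3)oc12)OC(=O)C(F)(F)F | intermediate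
12 | dibenzoxepinone: seven-membered ring made of the ketone carbon (later C4), a CH2 (later C3), flavone C8'' and C7'', the ether oxygen, and C8a and C4a of a 5,7-bis(benzyloxy)benzo ring; the flavone carries 5''-OBn and 4'''-OBn | O=C1Cc2c(Oc3cc(OCc4ccccc4)cc(OCc4ccccc4)c31)cc(OCc1ccccc1)c1c(=O)cc(-c3ccc(OCc4ccccc4)cc3)oc21 | intermediate
13 | 4-(benzyloxy)benzaldehyde | O=Cc1ccc(OCc2ccccc2)cc1 | starting material
14 | potassium aldolate of 12 and 13 (CH2 of 12 now bears the CH(O−)-[4-(benzyloxy)phenyl] group; stereoisomer mixture) | [K+].[O-]C(c1ccc(OCc2ccccc2)cc1)C1C(=O)c2c(OCc3ccccc3)cc(OCc3ccccc3)cc2Oc2cc(OCc3ccccc3)c3c(=O)cc(-c4ccc(OCc5ccccc5)cc4)oc3c21 | intermediate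
15 | (±)-trans-5,7-bis(benzyloxy)-2-[4-(benzyloxy)phenyl]-3-{5-(benzyloxy)-2-[4-(benzyloxy)phenyl]-7-hydroxy-4-oxo-4H-chromen-8-yl}chroman-4-one (racemate, both enantiomers written) | O=C1c2c(OCc3ccccc3)cc(OCc3ccccc3)cc2O[C@@H](c2ccc(OCc3ccccc3)cc2)[C@@H]1c1c(O)cc(OCc2ccccc2)c2c(=O)cc(-c3ccc(OCc4ccccc4)cc3)oc12.O=C1c2c(OCc3ccccc3)cc(OCc3ccccc3)cc2O[C@H](c2ccc(OCc3ccccc3)cc2)[C@H]1c1c(O)cc(OCc2ccccc2)c2c(=O)cc(-c3ccc(OCc4ccccc4)cc3)oc12 | intermediate
16 | (2R,3R,4S)-5,7-bis(benzyloxy)-2-[4-(benzyloxy)phenyl]-3-{5-(benzyloxy)-2-[4-(benzyloxy)phenyl]-7-hydroxy-4-oxo-4H-chromen-8-yl}chroman-4-ol | O[C@@H]1c2c(OCc3ccccc3)cc(OCc3ccccc3)cc2O[C@@H](c2ccc(OCc3ccccc3)cc2)[C@@H]1c1c(O)cc(OCc2ccccc2)c2c(=O)cc(-c3ccc(OCc4ccccc4)cc3)oc12 | intermediate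
17 | (2R,3S)-5,7-bis(benzyloxy)-2-[4-(benzyloxy)phenyl]-3-{5-(benzyloxy)-2-[4-(benzyloxy)phenyl]-7-hydroxy-4-oxo-4H-chromen-8-yl}chroman-4-one | O=C1c2c(OCc3ccccc3)cc(OCc3ccccc3)cc2O[C@@H](c2ccc(OCc3ccccc3)cc2)[C@@H]1c1c(O)cc(OCc2ccccc2)c2c(=O)cc(-c3ccc(OCc4ccccc4)cc3)oc12 | intermediate
18 | sodium salt of the 7''-O-sulfate of 17 | O=C1c2c(OCc3ccccc3)cc(OCc3ccccc3)cc2O[C@@H](c2ccc(OCc3ccccc3)cc2)[C@@H]1c1c(OS(=O)(=O)[O-])cc(OCc2ccccc2)c2c(=O)cc(-c3ccc(OCc4ccccc4)cc3)oc12.[Na+] | intermediate
19 | CNP0271389.1, (2R,3S)-naringenin-(3→8'')-apigenin 7''-O-(hydrogen sulfate) | O=C1c2c(O)cc(O)cc2O[C@@H](c2ccc(O)cc2)[C@@H]1c1c(OS(=O)(=O)O)cc(O)c2c(=O)cc(-c3ccc(O)cc3)oc12 | target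

**Totals and risks**

Total step count: 11. Longest linear sequence: 11 steps (from apigenin 1; the other building blocks 2, 4, 7 and 13 are commercial).

Steps most likely to fail:

1. Step 7. The aldol adduct may lose water to the arylidene ketone faster than the aryl group migrates, or the alkoxide may attack C7'' and leave the isomeric dihydrobenzofuran, so the ring contraction stalls. The fallback sets out from 12 and comes back at 15. Claisen–Schmidt condensation of 12 with 13 (piperidine, AcOH, toluene, reflux) should give the arylidene oxepinone F1. SNAr cleavage of its carbonyl-activated diaryl ether with hydroxide (KOH, DMSO/H2O, 60 °C) should give the 2'-hydroxychalcone bis-phenol F2. The classical base-mediated chalcone-to-flavanone cyclisation (NaOAc, EtOH, reflux) should then give 15.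

2. Step 8. Racemisation of C2 by ring opening may be slower than reduction, or the hindered C4 carbonyl (peri 5-benzyloxy group, bulky 3-aryl group) may be reduced slowly and with poor discrimination, which would lower the enantiomeric purity or the conversion. The fallback sets out from 15 and comes back at 17, leaving out 16, by classical resolution. Acylation of the 7''-OH with (1S)-camphanic chloride (Et3N, DMAP, CH2Cl2) should give the diastereomeric camphanates F3 (2R,3S) and F4 (2S,3R), to be separated by chromatography or crystallisation. Ammonolysis of the camphanate F3 (NH3, MeOH/THF, 0 °C) should give 17; F4 can be cleaved, racemised with base through the chalcone and recycled.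

3. Step 3. The allyl group may migrate to C6 instead of C8 (both ortho to O7), which would erode the regiochemical purity of everything that follows. The fallback sets out from 5 and comes back at 8, leaving out 6. Pd(PPh3)4 with morpholine should remove the allyl group to give 5,4'-di-O-benzylapigenin F5. NIS (DMF, 0 °C) should iodinate ortho to the free 7-OH at C8, the position not flanked by the 5-benzyloxy group, to give the 8-iodo phenol F6. Chan–Lam coupling with 7 should give the iodo diaryl ether F7, and Stille coupling with allyltributylstannane (Pd(PPh3)4, LiCl, DMF, 90 °C) should give 8.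

**Further compounds**

F1 | step 7 | 11-[4-(benzyloxy)benzylidene] derivative of dibenzoxepinone 12 (alkene geometry not controlled) | O=C1C(=Cc2ccc(OCc3ccccc3)cc2)c2c(Oc3cc(OCc4ccccc4)cc(OCc4ccccc4)c31)cc(OCc1ccccc1)c1c(=O)cc(-c3ccc(OCc4ccccc4)cc3)oc21
F2 | step 7 | 1-[2,4-bis(benzyloxy)-6-hydroxyphenyl]-3-[4-(benzyloxy)phenyl]-2-{5-(benzyloxy)-2-[4-(benzyloxy)phenyl]-7-hydroxy-4-oxo-4H-chromen-8-yl}prop-2-en-1-one (alkene geometry not controlled) | O=C(C(=Cc1ccc(OCc2ccccc2)cc1)c1c(O)cc(OCc2ccccc2)c2c(=O)cc(-c3ccc(OCc4ccccc4)cc3)oc12)c1c(O)cc(OCc2ccccc2)cc1OCc1ccccc1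
F3 | step 8 | 7''-O-[(1S)-camphanoyl] ester of (2R,3S)-17 | O=C1c2c(OCc3ccccc3)cc(OCc3ccccc3)cc2O[C@@H](c2ccc(OCc3ccccc3)cc2)[C@@H]1c1c(OC(=O)[C@@]56CC[C@@](C)(C(=O)O5)C6(C)C)cc(OCc2ccccc2)c2c(=O)cc(-c3ccc(OCc4ccccc4)cc3)oc12
F4 | step 8 | 7''-O-[(1S)-camphanoyl] ester of the (2S,3R) enantiomer of 17 | O=C1c2c(OCc3ccccc3)cc(OCc3ccccc3)cc2O[C@H](c2ccc(OCc3ccccc3)cc2)[C@H]1c1c(OC(=O)[C@@]56CC[C@@](C)(C(=O)O5)C6(C)C)cc(OCc2ccccc2)c2c(=O)cc(-c3ccc(OCc4ccccc4)cc3)oc12
F5 | step 3 | 5-(benzyloxy)-2-[4-(benzyloxy)phenyl]-7-hydroxy-4H-chromen-4-one | O=c1cc(-c2ccc(OCc3ccccc3)cc2)oc2cc(O)cc(OCc3ccccc3)c12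
F6 | step 3 | 5-(benzyloxy)-2-[4-(benzyloxy)phenyl]-7-hydroxy-8-iodo-4H-chromen-4-one | O=c1cc(-c2ccc(OCc3ccccc3)cc2)oc2c(I)c(O)cc(OCc3ccccc3)c12
F7 | step 3 | 5-(benzyloxy)-2-[4-(benzyloxy)phenyl]-7-[3,5-bis(benzyloxy)phenoxy]-8-iodo-4H-chromen-4-one | O=c1cc(-c2ccc(OCc3ccccc3)cc2)oc2c(I)c(Oc3cc(OCc4ccccc4)cc(OCc4ccccc4)c3)cc(OCc3ccccc3)c12
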